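**Plan**

- Retrosynthesis (eudesmane numbering: ring A = C1–C5 and C10, ring B = C5–C10, C11–C13 on C7): the C12 ester and C13 methylene go back to a C11–C12 silyloxyethyl arm, the O3 and O8 esters to two ketones, the C8 ketone to an exocyclic methylene, and C1–C2 to a dienone alkene. The C9–C10 bond is then cut, which opens ring B to a phenol carrying an allylic pivalate. C8–C9 and C6=C7 are cut last.
- Enabling feature: ring A (C1–C5, C10), with oxygen at C3, methyl at C4 and the methyl-bearing quaternary C10 para to C3, is a dearomatized 2,4-dimethylphenol whose C5 carries the C6 tether.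
- Forward: 2,6-dimethylbenzaldehyde is hydroxylated at the future C3 and joined to a butyrolactone (C6–C7). The lactone is opened, C9 and the C8 methylene are added, and palladium closes ring B onto the phenol, which becomes the ring A dienone.
- Ozonolysis, C1=C2 hydrogenation, two reductions and two acylations complete the core; the arm is then converted to the acrylate. C12 stays a silyl ether until O8 is acetylated, so no γ-lactone can form with O8.
- Stereochemistry: C7 from asymmetric hydrogenation; C10 from a chair-like closure with the C7 arm equatorial, reinforced by the ligand; C8 from equatorial hydride attack anti to the C10 methyl; C3 from axial hydride attack on the α face.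

Key step: step 11

Assumption: the sense of induction of (S)-BINAP in step 4 is taken by analogy with simpler substrates; if a first run shows the opposite sense, the mirror-image ligand is used and nothing else changes. In step 11 the ligand enantiomer is chosen to match the substrate, as checked in a first run.

**Step 1**
Reactants: 1 2,6-dimethylbenzaldehyde
Product: 2 3-bromo-2,6-dimethylbenzaldehyde
Conditions: NBS (1.05 equiv), CF3CO2H, H2SO4 (0.3 equiv), rt
Reagents that add atoms: N-bromosuccinimide, O=C1CCC(=O)N1Br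
Why: Electrophilic aromatic bromination goes to C3 because it is ortho to one methyl, para to the other and meta to the formyl group, and the acidic medium suppresses radical benzylic bromination.

**Step 2**
Reactants: 2 3-bromo-2,6-dimethylbenzaldehyde
Product: 4 3-hydroxy-2,6-dimethylbenzaldehyde, via aryl pinacol boronate 3 (not isolated)
Conditions: B2pin2, PdCl2(dppf) (3 mol%), KOAc, 1,4-dioxane, 85 °C; then NaBO3·4H2O, THF/H2O, rt
Reagents that add atoms: sodium perborate (the phenol oxygen), [Na+].[Na+].O[B-]1(O)OO[B-](O)(O)OO1; bis(pinacolato)diboron (boron of 3 only), CC1(C)OB(OC1(C)C)B1OC(C)(C)C(C)(C)O1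
Why: Miyaura borylation followed by perborate oxidation of the C–B bond converts the bromide into the phenol under conditions that the hindered aldehyde tolerates.

**Step 3**
Reactants: 4 3-hydroxy-2,6-dimethylbenzaldehyde; 5 diethyl (2-oxooxolan-3-yl)phosphonate
Product: 6 (3E)-3-[(3-hydroxy-2,6-dimethylphenyl)methylidene]oxolan-2-one
Conditions: KOtBu (2.1 equiv), THF, 0 °C to rt; aq. HCl work-up
Reagents that add atoms: none
Why: Horner–Wadsworth–Emmons olefination of the phosphonolactone anion, with the second equivalent of base holding the phenol as phenoxide, forms the C6=C7 bond and should favour the E-arylidene lactone.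

**Step 4**
Reactants: 6 (3E)-3-[(3-hydroxy-2,6-dimethylphenyl)methylidene]oxolan-2-one
Product: 7 (3R)-3-[(3-hydroxy-2,6-dimethylphenyl)methyl]oxolan-2-one
Conditions: H2 (80 bar), Ru(OAc)2[(S)-BINAP] (1 mol%), MeOH/CH2Cl2, 50 °C
Reagents that add atoms: none
Why: Asymmetric hydrogenation of an exocyclic α-arylidene lactone, in which the lactone carbonyl binds ruthenium and the BINAP ligand selects the alkene face, sets C7 as R.

**Step 5**
Reactants: 7 (3R)-3-[(3-hydroxy-2,6-dimethylphenyl)methyl]oxolan-2-one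
Product: 8 (2R)-4-hydroxy-2-[(3-hydroxy-2,6-dimethylphenyl)methyl]-N-methoxy-N-methylbutanamide
Conditions: MeNH(OMe)·HCl (4 equiv), AlMe3 (4 equiv), CH2Cl2, 0 °C to rt; aq. Rochelle salt
Reagents that add atoms: N,O-dimethylhydroxylamine hydrochloride, CNOC.Cl
Why: Weinreb aminolysis of the lactone by the aluminium amide opens the ring at the acyl carbon and leaves the adjacent C7 stereocentre untouched.

**Step 6**
Reactants: 8 (2R)-4-hydroxy-2-[(3-hydroxy-2,6-dimethylphenyl)methyl]-N-methoxy-N-methylbutanamide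
Product: 9 bis-TBS Weinreb amide, (2R)-4-(TBS-oxy)-2-{[3-(TBS-oxy)-2,6-dimethylphenyl]methyl}-N-methoxy-N-methylbutanamide
Conditions: TBSCl (2.5 equiv), imidazole, DMF, rt
Reagents that add atoms: tert-butyldimethylsilyl chloride, CC(C)(C)[Si](C)(C)Cl
Why: Silylation of both hydroxyl groups blocks relactonization and masks the phenol for the organometallic steps.

**Step 7**
Reactants: 9 bis-TBS Weinreb amide
Product: 10 chloromethyl ketone, (3R)-1-chloro-5-(TBS-oxy)-3-{[3-(TBS-oxy)-2,6-dimethylphenyl]methyl}pentan-2-one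
Conditions: ICH2Cl (2.5 equiv), MeLi·LiBr (2.2 equiv), THF/Et2O, −78 °C; aq. NH4Cl
Reagents that add atoms: chloroiodomethane, ClCI
Why: Chloromethyllithium, generated by iodine–lithium exchange in the presence of the substrate, adds once to the Weinreb amide through the chelated tetrahedral adduct (Nahm–Weinreb ketone synthesis) and forms C8–C9 without epimerizing C7.

**Step 8**
Reactants: 10 chloromethyl ketone
Product: 11 pivaloyloxymethyl ketone, (3R)-5-(TBS-oxy)-3-{[3-(TBS-oxy)-2,6-dimethylphenyl]methyl}-2-oxopentyl 2,2-dimethylpropanoate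
Conditions: CsO2CCMe3 (1.5 equiv), DMF, rt
Reagents that add atoms: caesium pivalate, CC(C)(C)C(=O)[O-].[Cs+]
Why: SN2 displacement of the activated α-chloroketone chloride by a weakly basic carboxylate installs the future allylic leaving group.

**Step 9**
Reactants: 11 pivaloyloxymethyl ketone
Product: 12 allylic pivalate, (3R)-5-(TBS-oxy)-3-{[3-(TBS-oxy)-2,6-dimethylphenyl]methyl}-2-methylidenepentyl 2,2-dimethylpropanoate
Conditions: Cp2Ti(μ-CH2)(μ-Cl)AlMe2 (1.3 equiv), pyridine (cat.), THF/toluene, −40 to 0 °C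
Reagents that add atoms: Tebbe reagent Cp2Ti(μ-CH2)(μ-Cl)AlMe2, written as its two halves, C=[Ti](C1C=CC=C1)C1C=CC=C1.C[Al](C)Cl
Why: Tebbe methylenation is non-basic, so the enolizable ketone becomes the 1,1-disubstituted alkene without epimerization at C7, and the hindered pivalate reacts much more slowly than the ketone.

**Step 10**
Reactants: 12 allylic pivalate
Product: 13 phenol allylic pivalate, (3R)-5-(TBS-oxy)-3-[(3-hydroxy-2,6-dimethylphenyl)methyl]-2-methylidenepentyl 2,2-dimethylpropanoate
Conditions: K2CO3 (0.5 equiv), MeOH, 0 °C to rt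
Reagents that add atoms: none
Why: Base-mediated methanolysis cleaves the aryl silyl ether much faster than the primary alkyl silyl ether or the pivalate, because phenoxide is the better leaving group at silicon.

**Step 11**
Reactants: 13 phenol allylic pivalate
Product: 14 (7R,10S)-12-(TBS-oxy)-8-methylidene-13-noreudesma-1,4-dien-3-one (7β arm, 10β methyl)
Conditions: Pd2(dba)3·CHCl3 (2.5 mol%), the matched enantiomer of the ANDEN-phenyl Trost ligand (7.5 mol%), Cs2CO3 (1.2 equiv), MeCN (0.01 M), rt to 40 °C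
Reagents that add atoms: none
Why: Zerovalent palladium ionizes the allylic pivalate to a 2-substituted π-allyl complex whose two CH2 termini are constitutionally equivalent, and the caesium phenoxide attacks one terminus from outside the metal through its methyl-bearing para carbon, forming C9–C10 and the cross-conjugated dienone. The closest known reaction type is the palladium-catalysed intramolecular asymmetric allylic dearomatization of phenols (a Tsuji–Trost alkylation by a phenoxide carbon), here closing a fused ring instead of the usual spiro ring. Ring B (C5, C6, C7, C8, C9, C10) closes in a 6-exo mode, and the allyl unit ends as the exocyclic C8 methylidene. The new quaternary centre C10 is set by a chair-like transition state that keeps the C7 arm equatorial, which places the arm and the C10 methyl cis, and the ligand antipode is chosen so that its face preference reinforces this substrate bias. The step needs para C-attack over ortho attack at C4 and over O-allylation: C10 carries the larger phenoxide coefficient and is flanked by C1–H, whereas C4 is wedged between C3–O and C5. O-allylation would give a strained eight-membered ether and is reversible under palladium, as ortho C-allylation should be, so the more stable cross-conjugated dienone should accumulate.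

**Step 12**
Reactants: 14 (7R,10S)-12-(TBS-oxy)-8-methylidene-13-noreudesma-1,4-dien-3-one
Product: 16 (7R,10S)-12-(TBS-oxy)-13-noreudesma-1,4-diene-3,8-dione, via spiro ozonide 15 (not isolated)
Conditions: O3 (1.0 equiv, metered as a CH2Cl2 solution), CH2Cl2, −78 °C; then Me2S, −78 °C to rt
Reagents that add atoms: ozone, [O-][O+]=O
Why: Criegee ozonolysis attacks the electron-rich 1,1-disubstituted alkene much faster than the two electron-poor dienone double bonds, and neutral reductive work-up unmasks the C8 ketone with the C7 arm in its stable equatorial position.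

**Step 13**
Reactants: 16 (7R,10S)-12-(TBS-oxy)-13-noreudesma-1,4-diene-3,8-dione
Product: 17 (7R,10R)-12-(TBS-oxy)-13-noreudesm-4-ene-3,8-dione
Conditions: H2 (1 atm), RhCl(PPh3)3 (10 mol%), toluene/EtOH, rt
Reagents that add atoms: none
Why: Homogeneous hydrogenation with RhCl(PPh3)3 saturates the accessible disubstituted C1=C2 bond of a cross-conjugated dienone and leaves the tetrasubstituted C4=C5 bond, as with steroidal 1,4-dien-3-ones and santonin.

**Step 14**
Reactants: 17 (7R,10R)-12-(TBS-oxy)-13-noreudesm-4-ene-3,8-dione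
Product: 18 (7R,8R,10R)-8-hydroxy-12-(TBS-oxy)-13-noreudesm-4-en-3-one (8β-OH)
Conditions: NaBH4 (1.0 equiv), MeOH/CH2Cl2 (1:1), −78 to −40 °C
Reagents that add atoms: none
Why: Borohydride reduces the saturated C8 ketone chemoselectively over the tetrasubstituted enone at low temperature, and hydride should enter equatorially from the α face because the axial C10 methyl blocks the axial β trajectory, giving the axial 8β-alcohol (8R).

**Step 15**
Reactants: 18 (7R,8R,10R)-8-hydroxy-12-(TBS-oxy)-13-noreudesm-4-en-3-one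
Product: 19 (7R,8R,10R)-8-acetoxy-12-(TBS-oxy)-13-noreudesm-4-en-3-one
Conditions: Ac2O, DMAP (0.2 equiv), pyridine, CH2Cl2, rt
Reagents that add atoms: acetic anhydride, CC(=O)OC(C)=O
Why: DMAP-catalysed acetylation esterifies the hindered axial alcohol with retention at C8.

**Step 16**
Reactants: 19 (7R,8R,10R)-8-acetoxy-12-(TBS-oxy)-13-noreudesm-4-en-3-one
Product: 20 (3S,7R,8R,10R)-8-acetoxy-12-(TBS-oxy)-13-noreudesm-4-en-3-ol (3β-OH)
Conditions: NaBH4, CeCl3·7H2O, MeOH, −78 °C
Reagents that add atoms: none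
Why: Luche 1,2-reduction delivers hydride axially on the α face of the enone, anti to the C10 methyl, which should give the pseudo-equatorial 3β-alcohol (3S) and spare the acetate.

**Step 17**
Reactants: 20 (3S,7R,8R,10R)-8-acetoxy-12-(TBS-oxy)-13-noreudesm-4-en-3-ol; 21 (2E)-3-methylpent-2-enoic acid
Product: 22 (3S,7R,8R,10R)-8-acetoxy-12-(TBS-oxy)-13-noreudesm-4-en-3-yl (2E)-3-methylpent-2-enoate
Conditions: DCC (1.3 equiv), DMAP (0.2 equiv), CH2Cl2, 0 °C to rt
Reagents that add atoms: none
Why: Steglich esterification acylates the allylic alcohol with retention at C3, and the mild low-temperature activation should avoid isomerization of the trisubstituted enoate.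

**Step 18**
Reactants: 22 (3S,7R,8R,10R)-8-acetoxy-12-(TBS-oxy)-13-noreudesm-4-en-3-yl (2E)-3-methylpent-2-enoate
Product: 23 (3S,7R,8R,10R)-8-acetoxy-12-hydroxy-13-noreudesm-4-en-3-yl (2E)-3-methylpent-2-enoate
Conditions: HF·pyridine, pyridine, THF, 0 °C to rt
Reagents that add atoms: none
Why: Buffered fluoride cleaves the primary silyl ether without touching the acetate or the allylic enoate.

**Step 19**
Reactants: 23 (3S,7R,8R,10R)-8-acetoxy-12-hydroxy-13-noreudesm-4-en-3-yl (2E)-3-methylpent-2-enoate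
Product: 24 (3S,7R,8R,10R)-8-acetoxy-12-oxo-13-noreudesm-4-en-3-yl (2E)-3-methylpent-2-enoate
Conditions: Dess–Martin periodinane (1.3 equiv), pyridine (3 equiv), CH2Cl2, rt
Reagents that add atoms: none
Why: Dess–Martin oxidation of the primary alcohol stops at the aldehyde under buffered, near-neutral conditions.

**Step 20**
Reactants: 24 (3S,7R,8R,10R)-8-acetoxy-12-oxo-13-noreudesm-4-en-3-yl (2E)-3-methylpent-2-enoate
Product: 26 (3S,7R,8R,10R)-8-acetoxy-12-oxoeudesma-4,11(13)-dien-3-yl (2E)-3-methylpent-2-enoate, via Mannich base 25 (not isolated)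
Conditions: CH2=NMe2+ I− (2 equiv), Et3N (4 equiv), CH2Cl2, rt
Reagents that add atoms: N,N-dimethylmethaniminium iodide (Eschenmoser's salt), C=[N+](C)C.[I-]
Why: Mannich reaction of the aldehyde enol with the iminium salt followed by base-induced loss of dimethylamine (Eschenmoser methylenation) installs C13, and only the aldehyde is enolizable enough to react beside the two esters.

**Step 21**
Reactants: 26 (3S,7R,8R,10R)-8-acetoxy-12-oxoeudesma-4,11(13)-dien-3-yl (2E)-3-methylpent-2-enoate
Product: 27 (3S,7R,8R,10R)-8-acetoxy-3-[(2E)-3-methylpent-2-enoyloxy]eudesma-4,11(13)-dien-12-oic acid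
Conditions: NaClO2, NaH2PO4, 2-methylbut-2-ene (20 equiv), tBuOH/H2O, 0 °C to rt
Reagents that add atoms: sodium chlorite, [Na+].[O-]Cl=O
Why: Pinnick oxidation converts the α-methylene aldehyde into the acrylic acid while the scavenger traps hypochlorous acid before it can reach the alkenes.

**Step 22**
Reactants: 27 (3S,7R,8R,10R)-8-acetoxy-3-[(2E)-3-methylpent-2-enoyloxy]eudesma-4,11(13)-dien-12-oic acid
Product: 28 methyl (3S,7R,8R,10R)-8-acetoxy-3-[(2E)-3-methylpent-2-enoyloxy]eudesma-4,11(13)-dien-12-oate (CNP0118541.1)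
Conditions: MeI (1.5 equiv), KHCO3 (1.5 equiv), DMF, 0 °C to rt
Reagents that add atoms: iodomethane, CI
Why: SN2 O-methylation of the carboxylate under anhydrous, weakly basic conditions gives the methyl ester without cleaving the acetate or the enoate.

**Compound list** (TBS = tert-butyldimethylsilyl)

1 | 2,6-dimethylbenzaldehyde | Cc1cccc(C)c1C=O | starting material
2 | 3-bromo-2,6-dimethylbenzaldehyde | Cc1ccc(Br)c(C)c1C=O | intermediate
3 | 2,6-dimethyl-3-(4,4,5,5-tetramethyl-1,3,2-dioxaborolan-2-yl)benzaldehyde | Cc1ccc(B2OC(C)(C)C(C)(C)O2)c(C)c1C=O | intermediate (not isolated)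
4 | 3-hydroxy-2,6-dimethylbenzaldehyde | Cc1ccc(O)c(C)c1C=O | intermediate
5 | diethyl (2-oxooxolan-3-yl)phosphonate | CCOP(=O)(OCC)C1CCOC1=O | starting material
6 | (3E)-3-[(3-hydroxy-2,6-dimethylphenyl)methylidene]oxolan-2-one | O=C1OCC/C1=C\c1c(C)ccc(O)c1C | intermediate
7 | (3R)-3-[(3-hydroxy-2,6-dimethylphenyl)methyl]oxolan-2-one | Cc1ccc(O)c(C)c1C[C@@H]1CCOC1=O | intermediate
8 | (2R)-4-hydroxy-2-[(3-hydroxy-2,6-dimethylphenyl)methyl]-N-methoxy-N-methylbutanamide | CON(C)C(=O)[C@@H](CCO)Cc1c(C)ccc(O)c1C | intermediate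
9 | (2R)-4-[(tert-butyldimethylsilyl)oxy]-2-({3-[(tert-butyldimethylsilyl)oxy]-2,6-dimethylphenyl}methyl)-N-methoxy-N-methylbutanamide | CON(C)C(=O)[C@@H](CCO[Si](C)(C)C(C)(C)C)Cc1c(C)ccc(O[Si](C)(C)C(C)(C)C)c1C | intermediate
10 | (3R)-5-[(tert-butyldimethylsilyl)oxy]-3-({3-[(tert-butyldimethylsilyl)oxy]-2,6-dimethylphenyl}methyl)-1-chloropentan-2-one | ClCC(=O)[C@@H](CCO[Si](C)(C)C(C)(C)C)Cc1c(C)ccc(O[Si](C)(C)C(C)(C)C)c1C | intermediate
11 | (3R)-5-[(tert-butyldimethylsilyl)oxy]-3-({3-[(tert-butyldimethylsilyl)oxy]-2,6-dimethylphenyl}methyl)-2-oxopentyl 2,2-dimethylpropanoate | CC(C)(C)C(=O)OCC(=O)[C@@H](CCO[Si](C)(C)C(C)(C)C)Cc1c(C)ccc(O[Si](C)(C)C(C)(C)C)c1C | intermediate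
12 | (3R)-5-[(tert-butyldimethylsilyl)oxy]-3-({3-[(tert-butyldimethylsilyl)oxy]-2,6-dimethylphenyl}methyl)-2-methylidenepentyl 2,2-dimethylpropanoate | CC(C)(C)C(=O)OCC(=C)[C@@H](CCO[Si](C)(C)C(C)(C)C)Cc1c(C)ccc(O[Si](C)(C)C(C)(C)C)c1C | intermediate
13 | (3R)-5-[(tert-butyldimethylsilyl)oxy]-3-[(3-hydroxy-2,6-dimethylphenyl)methyl]-2-methylidenepentyl 2,2-dimethylpropanoate | CC(C)(C)C(=O)OCC(=C)[C@@H](CCO[Si](C)(C)C(C)(C)C)Cc1c(C)ccc(O)c1C | intermediate (key-step precursor)
14 | (4aS,7R)-7-{2-[(tert-butyldimethylsilyl)oxy]ethyl}-1,4a-dimethyl-6-methylidene-5,6,7,8-tetrahydronaphthalen-2(4aH)-one | CC(C)(C)[Si](C)(C)OCC[C@H]1CC2=C(C)C(=O)C=C[C@]2(C)CC1=C | intermediate (key-step product)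
15 | secondary ozonide of 14: 1,2,4-trioxolane spiro-fused at C8, both spiro epimers | CC(C)(C)[Si](C)(C)OCC[C@H]1CC2=C(C)C(=O)C=C[C@]2(C)CC13OCOO3 | intermediate (not isolated)
16 | (4aS,7R)-7-{2-[(tert-butyldimethylsilyl)oxy]ethyl}-1,4a-dimethyl-7,8-dihydronaphthalene-2,6(4aH,5H)-dione | CC(C)(C)[Si](C)(C)OCC[C@H]1CC2=C(C)C(=O)C=C[C@]2(C)CC1=O | intermediate
17 | (4aR,7R)-7-{2-[(tert-butyldimethylsilyl)oxy]ethyl}-1,4a-dimethyl-4,4a,7,8-tetrahydronaphthalene-2,6(3H,5H)-dione | CC(C)(C)[Si](C)(C)OCC[C@H]1CC2=C(C)C(=O)CC[C@]2(C)CC1=O | intermediate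
18 | (4aR,6R,7R)-7-{2-[(tert-butyldimethylsilyl)oxy]ethyl}-6-hydroxy-1,4a-dimethyl-4,4a,5,6,7,8-hexahydronaphthalen-2(3H)-one | CC(C)(C)[Si](C)(C)OCC[C@H]1CC2=C(C)C(=O)CC[C@]2(C)C[C@H]1O | intermediate
19 | (2R,3R,8aR)-3-{2-[(tert-butyldimethylsilyl)oxy]ethyl}-5,8a-dimethyl-6-oxo-1,2,3,4,6,7,8,8a-octahydronaphthalen-2-yl acetate | CC(C)(C)[Si](C)(C)OCC[C@H]1CC2=C(C)C(=O)CC[C@]2(C)C[C@H]1OC(C)=O | intermediate
20 | (2R,3R,6S,8aR)-3-{2-[(tert-butyldimethylsilyl)oxy]ethyl}-6-hydroxy-5,8a-dimethyl-1,2,3,4,6,7,8,8a-octahydronaphthalen-2-yl acetate | CC(C)(C)[Si](C)(C)OCC[C@H]1CC2=C(C)[C@@H](O)CC[C@]2(C)C[C@H]1OC(C)=O | intermediate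
21 | (2E)-3-methylpent-2-enoic acid | CC/C(C)=C/C(=O)O | starting material
22 | (2S,4aR,6R,7R)-6-(acetyloxy)-7-{2-[(tert-butyldimethylsilyl)oxy]ethyl}-1,4a-dimethyl-2,3,4,4a,5,6,7,8-octahydronaphthalen-2-yl (2E)-3-methylpent-2-enoate | CC(C)(C)[Si](C)(C)OCC[C@H]1CC2=C(C)[C@@H](OC(=O)/C=C(\C)CC)CC[C@]2(C)C[C@H]1OC(C)=O | intermediate
23 | (2S,4aR,6R,7R)-6-(acetyloxy)-7-(2-hydroxyethyl)-1,4a-dimethyl-2,3,4,4a,5,6,7,8-octahydronaphthalen-2-yl (2E)-3-methylpent-2-enoate | OCC[C@H]1CC2=C(C)[C@@H](OC(=O)/C=C(\C)CC)CC[C@]2(C)C[C@H]1OC(C)=O | intermediate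
24 | (2S,4aR,6R,7R)-6-(acetyloxy)-1,4a-dimethyl-7-(2-oxoethyl)-2,3,4,4a,5,6,7,8-octahydronaphthalen-2-yl (2E)-3-methylpent-2-enoate | O=CC[C@H]1CC2=C(C)[C@@H](OC(=O)/C=C(\C)CC)CC[C@]2(C)C[C@H]1OC(C)=O | intermediate
25 | (2S,4aR,6R,7R)-6-(acetyloxy)-7-[1-(dimethylamino)-3-oxopropan-2-yl]-1,4a-dimethyl-2,3,4,4a,5,6,7,8-octahydronaphthalen-2-yl (2E)-3-methylpent-2-enoate, both C11 epimers | CN(C)CC(C=O)[C@H]1CC2=C(C)[C@@H](OC(=O)/C=C(\C)CC)CC[C@]2(C)C[C@H]1OC(C)=O | intermediate (not isolated)
26 | (2S,4aR,6R,7R)-6-(acetyloxy)-1,4a-dimethyl-7-(3-oxoprop-1-en-2-yl)-2,3,4,4a,5,6,7,8-octahydronaphthalen-2-yl (2E)-3-methylpent-2-enoate | C=C(C=O)[C@H]1CC2=C(C)[C@@H](OC(=O)/C=C(\C)CC)CC[C@]2(C)C[C@H]1OC(C)=O | intermediate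
27 | 2-[(2R,3R,4aR,7S)-3-(acetyloxy)-4a,8-dimethyl-7-{[(2E)-3-methylpent-2-enoyl]oxy}-1,2,3,4,4a,5,6,7-octahydronaphthalen-2-yl]prop-2-enoic acid | C=C(C(=O)O)[C@H]1CC2=C(C)[C@@H](OC(=O)/C=C(\C)CC)CC[C@]2(C)C[C@H]1OC(C)=O | intermediate
28 | methyl 2-[(2R,3R,4aR,7S)-3-(acetyloxy)-4a,8-dimethyl-7-{[(2E)-3-methylpent-2-enoyl]oxy}-1,2,3,4,4a,5,6,7-octahydronaphthalen-2-yl]prop-2-enoate | C=C(C(=O)OC)[C@H]1CC2=C(C)[C@@H](OC(=O)/C=C(\C)CC)CC[C@]2(C)C[C@H]1OC(C)=O | target

**Step count and risks**

Total step count: 22. Longest linear sequence: 22 steps (1 to 28); compounds 5 and 21 are purchased.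

Steps most likely to fail:

1. Step 11. The phenoxide may attack through the ortho carbon C4 or through oxygen instead of the para carbon C10, or the facial selectivity at C10 may be low. The fallback inverts the polarity of the same C9–C10 bond formation and sets out from Weinreb amide 9. Addition of (trimethylsilyl)methyllithium should give the β-ketosilane F1, Tebbe methylenation the allylsilane F2, and K2CO3 in methanol the free phenol allylsilane F3. Oxidation of F3 with PhI(OAc)2 in (CF3)2CHOH generates the phenoxenium ion, which the tethered allylsilane traps at the para carbon with loss of silicon, the same chair-like arrangement setting C10. The fallback comes back to the route at 14.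

2. Step 4. The di-ortho-substituted aryl ring is twisted out of the alkene plane, so the catalyst may discriminate the two alkene faces poorly. The fallback moves the stereo-defining hydrogenation to a carboxylate-chelating itaconate substrate and sets out from aldehyde 4. Stobbe condensation with dimethyl succinate (KOtBu, tBuOH) should give the half-ester F4, and hydrogenation with [Rh(cod){(S,S)-Et-DuPhos}]BF4 the (R)-succinate half-ester F5. BH3·SMe2 then reduces the free acid selectively, and the resulting hydroxy ester lactonizes under acid catalysis. The fallback comes back to the route at 7.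

3. Step 14. Hydride may be delivered from the axial β face, giving the equatorial 8α-alcohol, and the C8 configuration would then be wrong. The fallback sets the centre by SN2 inversion instead of by hydride delivery and sets out from 17. The 8α-alcohol F6 obtained from the reduction is treated with acetic acid, PPh3 and diisopropyl azodicarboxylate (Mitsunobu reaction), which should give the 8β-acetate directly with inversion. The fallback comes back to the route at 19.

**Further compounds**

F1 | step 11 | (3R)-5-[(tert-butyldimethylsilyl)oxy]-3-({3-[(tert-butyldimethylsilyl)oxy]-2,6-dimethylphenyl}methyl)-1-(trimethylsilyl)pentan-2-one | C[Si](C)(C)CC(=O)[C@@H](CCO[Si](C)(C)C(C)(C)C)Cc1c(C)ccc(O[Si](C)(C)C(C)(C)C)c1C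
F2 | step 11 | [(3R)-5-[(tert-butyldimethylsilyl)oxy]-3-({3-[(tert-butyldimethylsilyl)oxy]-2,6-dimethylphenyl}methyl)-2-methylidenepentyl]trimethylsilane | C[Si](C)(C)CC(=C)[C@@H](CCO[Si](C)(C)C(C)(C)C)Cc1c(C)ccc(O[Si](C)(C)C(C)(C)C)c1C
F3 | step 11 | 3-{(2R)-4-[(tert-butyldimethylsilyl)oxy]-2-[3-(trimethylsilyl)prop-1-en-2-yl]butyl}-2,4-dimethylphenol | C[Si](C)(C)CC(=C)[C@@H](CCO[Si](C)(C)C(C)(C)C)Cc1c(C)ccc(O)c1C
F4 | step 4 | (3E)-4-(3-hydroxy-2,6-dimethylphenyl)-3-(methoxycarbonyl)but-3-enoic acid | COC(=O)/C(CC(=O)O)=C/c1c(C)ccc(O)c1C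
F5 | step 4 | (3R)-4-(3-hydroxy-2,6-dimethylphenyl)-3-(methoxycarbonyl)butanoic acid | COC(=O)[C@@H](CC(=O)O)Cc1c(C)ccc(O)c1C
F6 | step 14 | (4aR,6S,7R)-7-{2-[(tert-butyldimethylsilyl)oxy]ethyl}-6-hydroxy-1,4a-dimethyl-4,4a,5,6,7,8-hexahydronaphthalen-2(3H)-one | CC(C)(C)[Si](C)(C)OCC[C@H]1CC2=C(C)C(=O)CC[C@]2(C)C[C@@H]1O
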